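At a fixed time of 12 h I ask how much of its Qb a flask has used, treating Qb as the limiting reagent in west and north, where less of it is charged than Qa.

all flasks: Qa 0.13 M; Qc 13 mM

| charge | Qb | remark | time |
|---|---|---|---|
| alpha | 0.077 M | run made earlier |  |
| delta | 0.096 M | run made earlier |  |
| north | 0.120 M |  | 12 h |
| west | 0.0910 M |  | 12 h |

| run | time / h | Qd / % | Qe / % | Qa / % |
|---|---|---|---|---|
| alpha | 1.50 | 21.1 | 7.7 | 72.7 |
| alpha | 4.00 | 30.6 | 9.8 | 57.5 |
| alpha | 8.00 | 32.7 | 12.5 | 51.4 |
| alpha | 12.0 | 29.6 | 16.7 | 54.3 |
| delta | 1.00 | 21.3 | 6.6 | 74.6 |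
| delta | 2.00 | 29.0 | 9.7 | 60.7 |
| delta | 5.00 | 37.9 | 14.1 | 47.7 |
| delta | 12.0 | 37.7 | 21.7 | 44.6 |

(each reading ± 1 percentage point)

- what was read earlier has a scatter of 1 percentage point, one standard deviation

* which of these there is most of at the end, counted by the Qa in it, north (Qa / Qe / Qd)
* which of these there is most of at the end, counted by the Qa in it, west (Qa / Qe / Qd)
* final amount of the leader among these, as a percentage of the Qa charged, in north
* final amount of the leader among these, as a percentage of the Qa charged, in west

From alpha to delta, more Qb leaves less Qa. West's charge lies between theirs, so I bound its final Qa by alpha's 54.3% above and delta's 44.6% below. North has more Qb than either: delta's reading is its ceiling, and spending its whole Qb charge at one Qb per Qa gives a floor of 7.69%.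

To tighten this I take one Qb per Qa lost. Delta gives 0.750 for the spent share u, the Qa lost by 12 h divided by the Qb charged, and alpha gives 0.772, each read with the scatter. In delta's last reading, Qd is a fraction 0.635 of Qd and Qe together.

West, Qa left = 1 − u·Qb/Qa: 47.5% to 46.0%; Qd 33.3%

North, from delta's u: Qa left 30.8%; Qd 44.0%

So I expect Qa to lead in west and Qd in north. The forecast reads the runs the same way: “Conversion of Qa stops at roughly 0.75–0.8 of the Qb/Qa ratio”. It gives Qd in north at 43% (38% to 48%) and Qa in west at 47% (44% to 50%), which lies inside my west bracket.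

    Qa + Qb + Qc ⇌ Qd + Qc, rate k1*[Qa]*[Qb]*[Qc] forward; the back reaction follows from the equilibrium constant (K = 35.0 M⁻¹, k = 250 M⁻² h⁻¹)
    Qa + Qb → Qe (k = 0.870 M⁻¹ h⁻¹)

West ends with 44.9% of Qa in the lead, 1.1 percentage points below my tightened bracket, and north with 43.6% of Qd. West still holds 21% of its Qb, unbound. Now take the neighbour of north charged with 0.033 M of Qa, which has 3.64 equiv of Qb. Delta's share 0.750 of that Qb is 2.73 times the Qa charged, more than the Qa that flask holds, so there Qa is the limiting one. Its own spent share is 0.235, with 14% of its Qa left.

Readings and results were generated by integration for substances that don't exist; the scatter is artificial.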